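The plan rests on cutting ring A, the dearomatised butyrylfilicinic acid ring (C1 ketone, C2 butyryl-bearing, C3 enol, C4 gem-dimethyl, C5 enol, C6 bridge-bearing), into a ketone unit C4–C5–C6 and a malonyl unit C1–C2–C3. It exploits the 1,3,5-tricarbonyl pattern, in which C4 and C6 are both alpha to C5 while C1 and C3 flank C2. An Effenberger-type double C-acylation of a regiodefined tetrasubstituted silyl enol ether of 2-methylpentan-3-one with malonyl dichloride forms C3–C4 and C1–C6 in one operation. The C6 methyl later becomes the first methylene bridge through a quinone methide; Mannich methylenations then build trimers A–B–C and F–E–D, which are joined last.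

Key step: step 2

Remark: the β-triketone ring A is drawn in one enol tautomer (the tautomers equilibrate freely) and the target has no stereocentre. Rings B to E are the four internal butyrylphloroglucinol rings counted from ring A, and ring F is the terminal C-methyl ring. Ring-A locants are those given in the first paragraph. Compounds 1, 3, 7 and 9 are taken to be commercial.

Step 1
Reactants: 1 2-methylpent-1-en-3-one
Product: 2 2-methyl-3-(triethylsilyloxy)pent-2-ene
Conditions: Et3SiH, RhCl(PPh3)3 (1 mol %), C6H6, 60 °C
Reagents that add atoms: triethylsilane CC[SiH](CC)CC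
Why: Rhodium-catalysed conjugate (1,4-) hydrosilylation of the enone should deliver hydride to the terminal CH2 and silicon to oxygen, so the tetrasubstituted enol ether forms as one regioisomer, with no E/Z question because the new alkene terminus carries two methyl groups.

Step 2
Reactants: 2 2-methyl-3-(triethylsilyloxy)pent-2-ene; 3 malonyl dichloride
Product: 5 methylfilicinic acid (3,5-dihydroxy-2,4,4-trimethylcyclohexa-2,5-dien-1-one), via 4,4-dimethyl-3,5-dioxoheptanoyl chloride 4 (not isolated)
Conditions: 3 (1.3 equiv), Et2O, −20 °C → rt; then aq KOH, BnEt3NCl (cat.), 0 °C → rt; HCl work-up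
Reagents that add atoms: none
Why: Malonyl dichloride (reacting through chlorocarbonylketene formed by loss of HCl) should C-acylate the tetrasubstituted enol-ether carbon of 2 with loss of Et3SiCl, which forms the C3–C4 bond and the quaternary gem-dimethyl centre and leaves the β-ketoacyl chloride 4; base then converts the ethyl ketone of 4 into its enolate, whose CH carbon (C6) attacks the acyl chloride or the derived acylketene and forms the C1–C6 bond. The closest known reaction type is the Effenberger cyclization, the α,α′-bis-C-acylation of ketone enol ethers with malonyl dichloride that gives cyclohexane-1,3,5-triones. Ring A closes in a 6-(enolendo)-exo-trig mode by intramolecular C-acylation. No stereocentre remains, because C6 is stereogenic only in the triketo tautomer and 5 should be isolated as the achiral, freely tautomerising enol. The step needs C- over O-acylation and acylation of the more substituted α-carbon first: the regiodefined enol ether 2 places the first acylation at C4, the resulting quaternary carbon blocks the enolisation that would lead to an aromatic 4-hydroxy-2-pyranone, and the delocalised trione enolate is the thermodynamic sink under the basic second stage.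

Step 3
Reactants: 5 methylfilicinic acid
Product: 6 2-butanoyl-3,5-dihydroxy-4,4,6-trimethylcyclohexa-2,5-dien-1-one
Conditions: n-PrCOCl (1.1 equiv), AlCl3 (3.5 equiv), PhNO2/CH2Cl2, 0 → 40 °C; aq HCl
Reagents that add atoms: butanoyl chloride CCCC(=O)Cl
Why: Friedel–Crafts C-acylation of the enolised trione should occur at its only unsubstituted nucleophilic carbon (the malonyl-derived ring-A C2), since C6 is blocked by its methyl group and any O-acyl isomer converges by Fries-type migration to the chelated 2-acyl trione.

Step 4
Reactants: 7 phloroglucinol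
Product: 8 1-(2,4,6-trihydroxyphenyl)butan-1-one
Conditions: n-PrCOCl (1.0 equiv), AlCl3 (4 equiv), PhNO2/CH2Cl2, rt → 50 °C; aq HCl
Reagents that add atoms: butanoyl chloride CCCC(=O)Cl
Why: Friedel–Crafts monoacylation, in which the three ring CH positions are equivalent and the chelated aryl ketone formed is deactivated toward a second acylation.

Step 5
Reactants: 9 2-methylphloroglucinol
Product: 10 1-(2,4,6-trihydroxy-3-methylphenyl)butan-1-one
Conditions: n-PrCOCl (1.0 equiv), AlCl3 (4 equiv), PhNO2/CH2Cl2, rt → 50 °C; aq HCl
Reagents that add atoms: butanoyl chloride CCCC(=O)Cl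
Why: Friedel–Crafts monoacylation at one of the two equivalent free ring positions of 9, so that a single regioisomer should result.

Step 6
Reactants: 6 2-butanoyl-3,5-dihydroxy-4,4,6-trimethylcyclohexa-2,5-dien-1-one; 8 1-(2,4,6-trihydroxyphenyl)butan-1-one
Product: 12 dimer A–B (ring A joined through the former C6 methyl carbon to ring B), via o-quinone methide 11 (not isolated)
Conditions: 8 (3 equiv), Ag2O (1.5 equiv), TEMPO (20 mol %), THF, 0 °C → rt, dark
Reagents that add atoms: none
Why: Oxidative dehydrogenation of the C-methyl trione with TEMPO/Ag2O (one-electron oxidation of the enolate, then hydrogen abstraction from the methyl group) is the known entry to the exocyclic methylene enetrione 11, which should be captured in situ by Friedel–Crafts-type conjugate addition of a free ring carbon of 8, used in excess against double alkylation, before tautomerisation restores both rings.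

Step 7
Reactants: 12 dimer A–B; 8 1-(2,4,6-trihydroxyphenyl)butan-1-one
Product: 14 trimer A–B–C, via Mannich base 13 (not isolated)
Conditions: Me2NCH2NMe2 (1.0 equiv), AcOH (cat.), 1,4-dioxane, rt; then 8 (4 equiv), 60 °C, N2 stream
Reagents that add atoms: bis(dimethylamino)methane CN(C)CN(C)C
Why: Mannich aminomethylation at the single free aromatic CH of ring B, then thermal loss of dimethylamine from the ortho-hydroxybenzylamine to an o-quinone methide that alkylates excess 8 in a Friedel–Crafts-type Michael addition, the excess keeping the new ring C from reacting twice.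

Step 8
Reactants: 10 1-(2,4,6-trihydroxy-3-methylphenyl)butan-1-one; 8 1-(2,4,6-trihydroxyphenyl)butan-1-one
Product: 16 dimer F–E, via Mannich base 15 (not isolated)
Conditions: Me2NCH2NMe2 (1.0 equiv), AcOH (cat.), 1,4-dioxane, rt; then 8 (4 equiv), 60 °C, N2 stream
Reagents that add atoms: bis(dimethylamino)methane CN(C)CN(C)C
Why: Mannich aminomethylation at the only free ring position of 10, then amine elimination to the o-quinone methide and Friedel–Crafts-type capture by excess 8.

Step 9
Reactants: 16 dimer F–E; 8 1-(2,4,6-trihydroxyphenyl)butan-1-one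
Product: 18 trimer F–E–D, via Mannich base 17 (not isolated)
Conditions: Me2NCH2NMe2 (1.0 equiv), AcOH (cat.), 1,4-dioxane, rt; then 8 (4 equiv), 60 °C, N2 stream
Reagents that add atoms: bis(dimethylamino)methane CN(C)CN(C)C
Why: The same Mannich aminomethylation, elimination and Friedel–Crafts-type alkylation sequence, now at the single free CH of ring E.

Step 10
Reactants: 18 trimer F–E–D; 14 trimer A–B–C
Product: 20 CNP0309827.0 (hexamer A–B–C–D–E–F), via Mannich base 19 (not isolated)
Conditions: Me2NCH2NMe2 (1.0 equiv), AcOH (cat.), 1,4-dioxane, rt; then 14 (1.0 equiv), 60 °C, N2 stream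
Reagents that add atoms: bis(dimethylamino)methane CN(C)CN(C)C
Why: Mannich aminomethylation of the one free CH of ring D and o-quinone methide alkylation of the one free CH of ring C should join the trimers, and neither partner can over-react because each has exactly one open aromatic position.

Compound list
1 | 2-methylpent-1-en-3-one | CCC(=O)C(C)=C | starting material
2 | 2-methyl-3-(triethylsilyloxy)pent-2-ene | CCC(O[Si](CC)(CC)CC)=C(C)C | intermediate
3 | malonyl dichloride (propanedioyl dichloride) | O=C(Cl)CC(=O)Cl | starting material
4 | 4,4-dimethyl-3,5-dioxoheptanoyl chloride (not isolated) | CCC(=O)C(C)(C)C(=O)CC(=O)Cl | intermediate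
5 | methylfilicinic acid, 3,5-dihydroxy-2,4,4-trimethylcyclohexa-2,5-dien-1-one (enol form of 2,6,6-trimethylcyclohexane-1,3,5-trione) | CC1=C(O)C(C)(C)C(O)=CC1=O | intermediate
6 | 2-butanoyl-3,5-dihydroxy-4,4,6-trimethylcyclohexa-2,5-dien-1-one | CCCC(=O)C1=C(O)C(C)(C)C(O)=C(C)C1=O | intermediate
7 | phloroglucinol (benzene-1,3,5-triol) | Oc1cc(O)cc(O)c1 | starting material
8 | 1-(2,4,6-trihydroxyphenyl)butan-1-one | CCCC(=O)c1c(O)cc(O)cc1O | intermediate
9 | 2-methylphloroglucinol (2-methylbenzene-1,3,5-triol) | Cc1c(O)cc(O)cc1O | starting material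
10 | 1-(2,4,6-trihydroxy-3-methylphenyl)butan-1-one | CCCC(=O)c1c(O)cc(O)c(C)c1O | intermediate
11 | o-quinone methide, 2-butanoyl-3-hydroxy-4,4-dimethyl-6-methylidenecyclohex-2-ene-1,5-dione (not isolated) | CCCC(=O)C1=C(O)C(C)(C)C(=O)C(=C)C1=O | intermediate
12 | dimer A–B, 2-butanoyl-6-[(3-butanoyl-2,4,6-trihydroxyphenyl)methyl]-3,5-dihydroxy-4,4-dimethylcyclohexa-2,5-dien-1-one | CCCC(=O)C1=C(O)C(C)(C)C(O)=C(Cc2c(O)cc(O)c(C(=O)CCC)c2O)C1=O | intermediate
13 | Mannich base of 12, with CH2NMe2 on the free carbon of ring B (not isolated) | CCCC(=O)C1=C(O)C(C)(C)C(O)=C(Cc2c(O)c(CN(C)C)c(O)c(C(=O)CCC)c2O)C1=O | intermediate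
14 | trimer A–B–C, dimer 12 with a (3-butanoyl-2,4,6-trihydroxyphenyl)methyl group on the free carbon of ring B | CCCC(=O)C1=C(O)C(C)(C)C(O)=C(Cc2c(O)c(Cc3c(O)cc(O)c(C(=O)CCC)c3O)c(O)c(C(=O)CCC)c2O)C1=O | intermediate
15 | Mannich base of 10, 1-[3-(dimethylaminomethyl)-2,4,6-trihydroxy-5-methylphenyl]butan-1-one (not isolated) | CCCC(=O)c1c(O)c(C)c(O)c(CN(C)C)c1O | intermediate
16 | dimer F–E, 1-[3-[(3-butanoyl-2,4,6-trihydroxyphenyl)methyl]-2,4,6-trihydroxy-5-methylphenyl]butan-1-one | CCCC(=O)c1c(O)c(C)c(O)c(Cc2c(O)cc(O)c(C(=O)CCC)c2O)c1O | intermediate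
17 | Mannich base of 16, with CH2NMe2 on the free carbon of ring E (not isolated) | CCCC(=O)c1c(O)c(C)c(O)c(Cc2c(O)c(CN(C)C)c(O)c(C(=O)CCC)c2O)c1O | intermediate
18 | trimer F–E–D, dimer 16 with a (3-butanoyl-2,4,6-trihydroxyphenyl)methyl group on the free carbon of ring E | CCCC(=O)c1c(O)c(C)c(O)c(Cc2c(O)c(Cc3c(O)cc(O)c(C(=O)CCC)c3O)c(O)c(C(=O)CCC)c2O)c1O | intermediate
19 | Mannich base of 18, with CH2NMe2 on the free carbon of ring D (not isolated) | CCCC(=O)c1c(O)c(C)c(O)c(Cc2c(O)c(Cc3c(O)c(CN(C)C)c(O)c(C(=O)CCC)c3O)c(O)c(C(=O)CCC)c2O)c1O | intermediate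
20 | CNP0309827.0, hexamer A–B–C–D–E–F | CCCC(=O)C1=C(O)C(C)(C)C(O)=C(Cc2c(O)c(Cc3c(O)c(Cc4c(O)c(Cc5c(O)c(Cc6c(O)c(C)c(O)c(C(=O)CCC)c6O)c(O)c(C(=O)CCC)c5O)c(O)c(C(=O)CCC)c4O)c(O)c(C(=O)CCC)c3O)c(O)c(C(=O)CCC)c2O)C1=O | target

Total step count: 10. Longest linear sequence: 6 steps (steps 1, 2, 3, 6, 7, 10).

Steps most likely to fail

Step 2. After the first C-acylation, closure through the ketone oxygen (enol lactone formation) or hydrolysis and decarboxylation of the β-ketoacyl chloride may outrun the carbocyclisation. The fallback separates the two acylations and sets out from 2. A Mukaiyama-type C-acylation with methyl 3-chloro-3-oxopropanoate (COC(=O)CC(=O)Cl; ZnCl2, CH2Cl2, 0 °C) would give methyl 4,4-dimethyl-3,5-dioxoheptanoate F1. A Dieckmann cyclisation of its dianion (t-BuOK, THF, rt; then HCl) would close the ring through C6 and come back to the route at 5.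

Step 6. Oxidation of the phenolic partner and self-dimerisation of the quinone methide by hetero-Diels–Alder reaction may compete with its capture. The fallback replaces the oxidation by halogenation and elimination and sets out from 6. Electrophilic bromination at the methyl-bearing enol carbon (NBS, CH2Cl2, 0 °C) would give the racemic 6-bromo-2-butanoyl-3-hydroxy-4,4,6-trimethylcyclohex-2-ene-1,5-dione F2. Dehydrobromination with Et3N in the presence of excess 8 (THF, −20 °C → rt) would release the same quinone methide under non-oxidising conditions and come back at 12.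

Step 10. Thermal retro-Friedel–Crafts cleavage and exchange of the existing methylene bridges may occur while the neutral Mannich base slowly releases its quinone methide. The fallback uses a discrete, more labile electrophile and sets out from 18. The Mannich base 19 would be isolated and N-methylated (MeI, acetone, rt) to the trimethylammonium iodide of the trimer F–E–D F3. Treatment of this salt with 14 and NaHCO3 (aqueous MeCN, 0 °C → rt) would release the quinone methide by base-induced loss of trimethylamine at low temperature and come back at 20.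

Further compounds
F1 | step 2 | methyl 4,4-dimethyl-3,5-dioxoheptanoate | CCC(=O)C(C)(C)C(=O)CC(=O)OC
F2 | step 6 | 6-bromo-2-butanoyl-3-hydroxy-4,4,6-trimethylcyclohex-2-ene-1,5-dione (racemic) | CCCC(=O)C1=C(O)C(C)(C)C(=O)C(C)(Br)C1=O
F3 | step 10 | trimethylammonium iodide of the trimer F–E–D (N-methylated Mannich base 19) | CCCC(=O)c1c(O)c(C)c(O)c(Cc2c(O)c(Cc3c(O)c(C[N+](C)(C)C)c(O)c(C(=O)CCC)c3O)c(O)c(C(=O)CCC)c2O)c1O.[I-]
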